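I had no rate constants for this flask, so I reckoned from its charges and readings, following one molecule of starting material and asking where it could end.

| flask | starting material | reagent | protic impurity | free catalyst | temperature | remark | time |
|---|---|---|---|---|---|---|---|
| delta | 0.25 M | 0.75 M | 0.075 M | 50 mM | 5 °C | the very flask that is asked about, followed so far |  |
| gamma | 0.25 M | 0.75 M | 0.075 M | 50 mM | 0 °C | run made earlier |  |
| flask | 0.25 M | 0.750 M | 0.0750 M | 50 mM | 5 °C |  | 6.0 h |

- delta (time / min: product / %, starting material / %): 30.0: 37, 21; 50.0: 45, 10; 80.0: 49, 0; 120: 54, 4; 240: 57, 0; 360: 55, 4
- gamma (time / min: product / %, starting material / %): 30.0: 28, 28; 50.0: 38, 17; 80.0: 49, 8; 120: 51, 0; 240: 55, 0; 360: 54, 0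

(standard deviation of a reading: 2 percentage points)

- Wednesday's: change nothing and wait 12 h more
- Sunday's: at 6.0 h take out 90% of the product then present, then wait 12 h
- Saturday's: at 6.0 h add free catalyst, 100% of the amount charged, then wait 12 h
- Friday's: at 6.0 h add reagent, 50.0% of the amount charged, then wait 12 h
- Thursday's: at 6.0 h raise the temperature by 20 K, then wait 12 h

- product, in percent of the starting material first charged, at 6.0 h
- which option adds most product ("none" when 2 percentage points or less is all one gets) (Wednesday's / Sunday's / Saturday's / Friday's / Thursday's / none)
- product present, with what was taken out counted in, in percent of the starting material first charged, after Wednesday's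
- product present, with what was taken out counted in, in percent of the starting material first charged, after Sunday's

- removed product is counted in
- additions bring no volume worth counting

With the main step by itself, starting material turning into product, each molecule arrives, and product should level at the whole charge. But the delta product readings averaged 55.3% from 120 min on, while starting material read 0% and 4% at the last two times. Next I added the protic impurity, supposing that it destroys starting material one for one. That fork takes c(protic impurity)/c(starting material) = 30.0%, and the ceiling falls to 70.0%. Then I added the catalyst, supposing that each catalyst molecule can carry one molecule of starting material or its descendant. That can hold back 20.0% of the charge, so product should stand between 50.0% and 70.0%, and the reading does.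

So I took 15 percentage points to be sitting on the catalyst. I call the load the part of the catalyst that carries such a molecule, the held share of the charge over what the catalyst could hold: 73.3%.

Now I expected 55.3% at 6.0 h and the same after waiting: the last delta product readings were 54%, 57% and 55%, with 2 points of scatter on each. More reagent offered nothing I could count on. The gamma level of 53.3% against 55.3%, with 2 points of scatter on a reading, gave no ground to hope for much from heat. Fresh catalyst at the same load should take up 15 points of product. My wager was that the held molecules stay in balance with the product around them, so Sunday's should free some of them, gaining more than 2 points and at most 15 points.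

The forecast gave 55.5%, none as the best option and 55.5% after Sunday's, on the ground that “the simplest reading is an irreversible end”, and on Sunday's it parted from my wager.

The flask gave 54.3% at 6.0 h, and Sunday's added 6.6 points, reaching 60.9%. In this flask at 360 min, catalyst intermediate C stood at 42.2% and catalyst intermediate D at 36.5% of the catalyst, with free catalyst at 21.3%, so the two bound forms came to 78.7% against my load of 73.3%.

    starting material + free catalyst → catalyst intermediate A (k = 2.79 M⁻¹ min⁻¹, Ea = 49.0 kJ mol⁻¹)
    catalyst intermediate A ⇌ catalyst intermediate B (K = 0.616, k = 0.670 min⁻¹, Ea = 71.0 kJ mol⁻¹, ΔH = −21.0 kJ mol⁻¹)
    reagent + catalyst intermediate B → catalyst intermediate C (k = 3.65 M⁻¹ min⁻¹, Ea = 60.0 kJ mol⁻¹)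
    catalyst intermediate C ⇌ by-product + catalyst intermediate D (K = 0.133 M, k = 6.79 min⁻¹, Ea = 80.0 kJ mol⁻¹, ΔH = −48.0 kJ mol⁻¹)
    catalyst intermediate D ⇌ free catalyst + product (K = 0.0792 M, k = 0.435 min⁻¹, Ea = 87.0 kJ mol⁻¹, ΔH = −43.0 kJ mol⁻¹)
    starting material + protic impurity → quenched substrate (k = 9.29 M⁻¹ min⁻¹, Ea = 37.0 kJ mol⁻¹)
    (constants at 5 °C)

For a neighbouring flask, the same but with 0.020 M of free catalyst, the same load gave me 64.1% of product, and that neighbouring flask stood at 62.4% at 6.0 h with 1.0% of its starting material still there.

All runs come from a simulation on assumed constants.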